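Temperature separates the flasks asked about: Tuesday's stands at 25 °C, Wednesday's at 45 °C and Saturday's at 65 °C, while Thursday's goes from 25 °C to 65 °C at 15 h. Their charges are equal.

| flask | left-handed substrate | right-handed substrate | gas | free catalyst | added ligand | temperature | remark | time |
|---|---|---|---|---|---|---|---|---|
| dawn | 0.024 M | 0.024 M | 1.1 mM (held) | 5.3 mol% | 1.1 mM | 35 °C | run made earlier |  |
| summer | 0.037 M | 0.037 M | 1.1 mM (held) | 5.3 mol% | 1.1 mM | 57 °C | run made earlier |  |
| autumn | 0.017 M | 0.017 M | 1.1 mM (held) | 11 mol% | 1.1 mM | 35 °C | run made earlier |  |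
| Wednesday's | 0.017 M | 0.017 M | 1.1 mM (held) | 5.3 mol% | 1.1 mM | 45 °C |  | 30 h |
| Thursday's | 0.017 M | 0.017 M | 1.1 mM (held) | 5.3 mol% | 1.1 mM |  | at 25 °C until 15 h, from then on at 65 °C | 30 h |
| Saturday's | 0.017 M | 0.017 M | 1.1 mM (held) | 5.3 mol% | 1.1 mM | 65 °C |  | 30 h |
| Tuesday's | 0.017 M | 0.017 M | 1.1 mM (held) | 5.3 mol% | 1.1 mM | 25 °C |  | 30 h |

| run | time / h | left-handed product / % | right-handed product / % | left-handed substrate / % |
|---|---|---|---|---|
| dawn | 10.0 | 10.4 | 5.7 | 40.2 |
| dawn | 20.0 | 12.4 | 8.5 | 37.8 |
| dawn | 30.0 | 12.9 | 5.9 | 37.8 |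
| dawn | 40.0 | 10.5 | 9.3 | 38.1 |
| dawn | 50.0 | 13.0 | 8.1 | 38.7 |
| dawn | 60.0 | 12.0 | 7.0 | 38.3 |
| summer | 1.50 | 3.1 | 0.4 | 47.0 |
| summer | 3.00 | 1.8 | 4.5 | 43.8 |
| summer | 4.00 | 4.5 | 3.3 | 43.7 |
| summer | 6.00 | 8.0 | 3.8 | 40.7 |
| summer | 12.0 | 10.2 | 8.3 | 36.3 |
| summer | 20.0 | 10.3 | 7.1 | 36.6 |
| autumn | 5.00 | 9.8 | 5.4 | 40.3 |
| autumn | 8.00 | 12.9 | 7.8 | 37.2 |
| autumn | 15.0 | 16.6 | 11.5 | 32.5 |
| autumn | 30.0 | 17.8 | 12.9 | 33.2 |
| autumn | 60.0 | 16.2 | 10.6 | 33.9 |

(readings scatter by 1 percentage point)

- free catalyst is single-handed; left-handed substrate and right-handed substrate are mirror images of each other, charged as a racemate, each of them at the stated concentration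
- what was read earlier has a scatter of 1 percentage point, one standard deviation
- at the start none of the gas is in solution
- an excess is the difference of the two amounts in percent of their sum
- an excess is below zero if the other one leads

1. the best flask by excess of left-handed product over right-handed product; "all alike" if 1.5 percentage points covers them all (Wednesday's / Thursday's / Saturday's / Tuesday's / all alike)
2. excess of left-handed product over right-handed product at the end, Wednesday's
3. excess of left-handed product over right-handed product at the end, Thursday's
4. excess of left-handed product over right-handed product at the end, Saturday's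
5. excess of left-handed product over right-handed product at the end, Tuesday's

1. We compare two times: τ_L, the half-life of the left-handed substrate, and τ_R, that of the right-handed substrate. We assume each is used first-order in itself, with the same catalyst over the same hours in one flask. The catalyst's fate then cancels from τ_R/τ_L, which equals the ratio of the logarithms of the fractions remaining.

2. In the autumn run the products stand still from 15.0 h on. Averaging those readings, with each substrate charged as half the total, gives 1.55 for s, the selectivity factor τ_R/τ_L, as a reading.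

3. At small conversion the excess approaches E, which is s minus one over s plus one: 21.5%. The autumn run reads 18.2%, lower than E, with 28.5% of the charge read as product.

4. The summer run, at 57 °C, reads 14.2% from its last two readings. With products this small, that excess carries a scatter of about 5.6 percentage points. We therefore keep s unchanged and expect each flask just under E, alike within the margin.

5. The forecast differs: Tuesday's 25%, Thursday's 23%, Wednesday's 19%, Saturday's 14%, best Tuesday's. Its ground is a selectivity factor that falls as the temperature rises: “s ≈ 1.7 at 25 °C, 1.5 at 45 °C and 1.33 at 65 °C”.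

The flasks give Tuesday's 21.1%, Thursday's 21.1%, Wednesday's 20.7% and Saturday's 20.2%: all alike.

    partner + free catalyst + left-handed substrate → free catalyst + left-handed product (k = 69000 M⁻² h⁻¹, Ea = 44.0 kJ mol⁻¹)
    partner + free catalyst → spent catalyst (k = 250 M⁻¹ h⁻¹, Ea = 64.0 kJ mol⁻¹)
    gas ⇌ partner, rate k3*(csat - [partner]) (kL = 2.10 h⁻¹)
    free catalyst + added ligand ⇌ idle complex, settled at all times (K = 530 M⁻¹, ΔH = 22.0 kJ mol⁻¹)
    partner + free catalyst + right-handed substrate → free catalyst + right-handed product (k = 43000 M⁻² h⁻¹, Ea = 45.0 kJ mol⁻¹)
    (constants at 25 °C)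

The forecast and the flasks part most on Saturday's. There, 91% of the left-handed substrate remains, and our s turns that into 94.1% of the right-handed substrate; the flask holds 94%. A neighbour of Thursday's, charged with 21 mol% of free catalyst, keeps 43% of its left-handed substrate, so s gives 58.0% of the right-handed one, and the flask holds 59%. That neighbour ends at an excess of 16.3%, lower than Thursday's 21.1%.

(The numbers in the tables were generated by integration from invented constants; scatter was added.)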